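**Retrosynthetic overview**
- Feature used: pyran C4=C3–C2(CH3)(O1) plus side-chain C1'–C5' form one C10 unit, CH=CH–C(CH3)(O)–CH2CH2–CH=C(CH3)–CH2, and side-chain C6'–C13' (with the C8' carbinol) repeat it head to tail. Ring C2 and C8' are both (S), so one enantiopure alkynol, (S)-3,7-dimethyloct-6-en-1-yn-3-ol, can supply all 20 non-aromatic carbons and both stereocentres.
- Last ring bond: O1–C8a, by palladium-catalysed etherification of a (Z)-styrenyl tertiary alcohol onto an ortho C–Br bond, so the C2–O bond is never broken. The benzene ring is bought; the pyran is the only ring made and it closes after the whole skeleton is in place.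
- Skeleton: C4–C4a by iodide-selective Sonogashira coupling to a 2-bromo-1-iodoarene and C5'–C6' by allyl–alkenyl Stille coupling, both in one flask on an alkynyl allylic chloride. The (E)-vinylstannane partner is made from the same alkynol.
- The alkynol comes from geraniol (Sharpless epoxidation, then epoxy chloride double elimination); the arene comes from 4-methoxy-2-methylaniline.

Key step: step 11

Remark: both carbinol carbons are read from the SMILES as (S); the tertiary hydroxyls are carried unprotected throughout, and only the phenol is masked (as its triisopropylsilyl ether).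

**Route**

Step 1
Reactants: 1 geraniol
Product: 2 [(2S,3S)-3-methyl-3-(4-methylpent-3-en-1-yl)oxiran-2-yl]methanol ((2S,3S)-2,3-epoxygeraniol)
Conditions: Ti(OiPr)4 (5 mol %), L-(+)-diethyl tartrate (6 mol %), t-BuOOH (anhydrous, decane), 4 Å MS, CH2Cl2, −20 °C
Reagents that add atoms: tert-butyl hydroperoxide, CC(C)(C)OO
Why: Sharpless asymmetric epoxidation, in which the titanium tartrate complex binds the allylic hydroxyl and delivers oxygen to one face of the 2,3-alkene only (the 6,7-alkene has no directing group), so that the L-(+)-tartrate sets both new centres as (S).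

Step 2
Reactants: 2 (2S,3S)-2,3-epoxygeraniol
Product: 3 (2S,3R)-3-(chloromethyl)-2-methyl-2-(4-methylpent-3-en-1-yl)oxirane (same spatial arrangement as 2; only the descriptor of the CH–O carbon changes because CH2Cl outranks the ring carbon)
Conditions: PPh3, CCl4, NaHCO3, reflux
Reagents that add atoms: carbon tetrachloride, ClC(Cl)(Cl)Cl
Why: Appel chlorination of the primary alcohol under bicarbonate buffering, which should leave the epoxide closed and touches no stereocentre.

Step 3
Reactants: 3 epoxy chloride
Product: 5 (S)-3,7-dimethyloct-6-en-1-yn-3-ol, via chlorovinyl lithium alkoxide 4 (not isolated)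
Conditions: n-BuLi (3.3 equiv), THF, −40 to −20 °C; then aq NH4Cl
Reagents that add atoms: none
Why: Base-induced double elimination of a 2,3-epoxy chloride, in which deprotonation at CH2Cl opens the epoxide to the chlorovinyl alkoxide 4, a second equivalent removes HCl to give the alkyne and a third holds it as the acetylide, so the C3–O bond is never broken and the (S) carbinol is carried over unchanged.

Step 4
Reactants: 5 (S)-3,7-dimethyloct-6-en-1-yn-3-ol
Product: 6 (3S,6E)-3,7-dimethyloct-6-en-1-yne-3,8-diol
Conditions: SeO2 (0.3 equiv), t-BuOOH (2.5 equiv), salicylic acid (0.1 equiv), CH2Cl2, rt, stopped at partial conversion with recovery of 5; work-up with NaBH4, MeOH, 0 °C only to return any over-oxidised enal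
Reagents that add atoms: tert-butyl hydroperoxide, CC(C)(C)OO
Why: Catalytic SeO2 allylic oxidation (ene reaction followed by [2,3]-sigmatropic shift) should go to the (E)-methyl group at the more substituted end of the trisubstituted alkene, while the only propargylic carbon is quaternary and the tertiary alcohol cannot be oxidised, so the stereocentre is untouched.

Step 5
Reactants: 6 (3S,6E)-3,7-dimethyloct-6-en-1-yne-3,8-diol
Product: 7 (3S,6E)-8-chloro-3,7-dimethyloct-6-en-1-yn-3-ol
Conditions: NCS (1.2 equiv), Me2S (1.3 equiv), CH2Cl2, −40 to 0 °C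
Reagents that add atoms: N-chlorosuccinimide, O=C1CCC(=O)N1Cl
Why: Corey–Kim chlorination, in which the chlorosulfonium reagent activates only the unhindered primary allylic hydroxyl and chloride displaces it in SN2 fashion without allylic transposition, while the tertiary propargylic alcohol cannot be displaced and stays free.

Step 6
Reactants: 5 (S)-3,7-dimethyloct-6-en-1-yn-3-ol
Product: 8 (1E,3S)-3,7-dimethyl-1-(tributylstannyl)octa-1,6-dien-3-ol
Conditions: Bu3SnH (1.1 equiv, slow addition), PdCl2(PPh3)2 (2 mol %), THF, 0 °C to rt; chromatography on Et3N-deactivated silica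
Reagents that add atoms: tributyltin hydride, CCCC[SnH](CCCC)CCCC
Why: Palladium-catalysed hydrostannation adds Sn–H syn across the terminal alkyne to give the E alkene, and the bulk of the quaternary carbinol carbon should direct tin to the terminal carbon, with the stereocentre untouched.

Step 7
Reactants: 9 4-methoxy-2-methylaniline
Product: 10 2-iodo-4-methoxy-6-methylaniline
Conditions: BnMe3N+ ICl2− (1.05 equiv), CaCO3, CH2Cl2/MeOH, rt
Reagents that add atoms: benzyltrimethylammonium dichloroiodate, C[N+](C)(C)Cc1ccccc1.Cl[I-]Cl
Why: Electrophilic aromatic iodination directed by the amino group, whose para position carries the methoxy group and whose other ortho position carries the methyl group, so iodine should enter the single free ortho position.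

Step 8
Reactants: 10 2-iodo-4-methoxy-6-methylaniline
Product: 12 2-bromo-1-iodo-5-methoxy-3-methylbenzene, via arenediazonium salt 11 (not isolated)
Conditions: t-BuONO (1.5 equiv), CuBr2 (1.2 equiv), MeCN, 0 to 60 °C
Reagents that add atoms: copper dibromide, [Cu+2].[Br-].[Br-]
Why: Sandmeyer bromination under anhydrous alkyl nitrite conditions, in which the amine is diazotised in the flask and the diazonium group is replaced by bromide through copper-mediated electron transfer, leaving the aryl iodide and the ether intact.

Step 9
Reactants: 12 2-bromo-1-iodo-5-methoxy-3-methylbenzene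
Product: 13 4-bromo-3-iodo-5-methylphenol
Conditions: BBr3 (1.5 equiv), CH2Cl2, −78 to 0 °C; then H2O
Reagents that add atoms: none
Why: Lewis acid cleavage of the aryl methyl ether (boron coordination, then bromide attack on the methyl group), to which the aryl halides are inert.

Step 10
Reactants: 13 4-bromo-3-iodo-5-methylphenol
Product: 14 (4-bromo-3-iodo-5-methylphenoxy)triisopropylsilane
Conditions: TIPSCl (1.2 equiv), imidazole (2.5 equiv), DMF, rt
Reagents that add atoms: triisopropylsilyl chloride, CC(C)[Si](Cl)(C(C)C)C(C)C
Why: Standard imidazole-promoted silylation of a phenol, chosen because the bulky silyl ether should survive amine, hydrogenation and carbonate conditions and come off with fluoride alone at the end.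

Step 11
Reactants: 7 (3S,6E)-8-chloro-3,7-dimethyloct-6-en-1-yn-3-ol; 8 (1E,3S)-3,7-dimethyl-1-(tributylstannyl)octa-1,6-dien-3-ol; 14 (4-bromo-3-iodo-5-methylphenoxy)triisopropylsilane
Product: 16 (3S,6E,9E,11S)-1-[2-bromo-3-methyl-5-(triisopropylsilyloxy)phenyl]-3,7,11,15-tetramethylhexadeca-6,9,14-trien-1-yne-3,11-diol, via C20 alkynediol 15 (not isolated)
Conditions: 7 (1.0 equiv), 8 (1.0 equiv), Pd2(dba)3 (2.5 mol %), degassed DMF, rt, dark, no base, no copper, until 7 is consumed; then 14 (1.0 equiv), PPh3 (10 mol %), CuI (5 mol %), i-Pr2NH (3 equiv), rt; aq KF work-up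
Reagents that add atoms: none
Why: Zerovalent palladium ionises the allylic C–Cl bond of 7 to a π-allyl palladium chloride, the alkenylstannane 8 transmetalates and reductive elimination at the unsubstituted CH2 terminus gives the E,E skipped diene 15, after which the same palladium, now with PPh3, CuI and amine, inserts into the C–I bond of 14 and couples the copper acetylide of 15 to give 16. The closest known reaction types are the Stille coupling of alkenylstannanes with primary allylic chlorides to 1,4-dienes and the iodide-selective Sonogashira coupling of tertiary propargylic alcohols, which are here only run one after the other in one flask. No ring is closed and no stereocentre is created: both (S) carbinol carbons enter with 7 and 8 and their C–O bonds are not involved, and the alkene geometries are carried over because transmetalation retains the vinyl geometry and the π-allyl intermediate should be trapped faster than it isomerises. The step needs the right pairing of partners, coupling at the primary allyl terminus and iodide-over-bromide selectivity; these are secured respectively by the staged addition (without base or copper the alkyne C–H and both tertiary hydroxyls stay passive, including the hydroxyl of 7 that could otherwise close a tetrahydrofuran onto the π-allyl), by the substitution pattern of the allyl unit, and by the faster oxidative addition of the C–I bond next to a C–Br bond that is flanked by two ortho substituents.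

Step 12
Reactants: 16 aryl alkyne diol
Product: 17 (1Z,3S,6E,9E,11S)-1-[2-bromo-3-methyl-5-(triisopropylsilyloxy)phenyl]-3,7,11,15-tetramethylhexadeca-1,6,9,14-tetraene-3,11-diol
Conditions: H2 (1 atm), Lindlar catalyst (Pd on CaCO3 poisoned with Pb(OAc)2), quinoline, EtOAc, rt, stopped after one equivalent of H2
Reagents that add atoms: none
Why: Lindlar semihydrogenation delivers H2 syn on the poisoned palladium surface to give the (Z)-styrene, and the conjugated alkyne should bind far better than the trisubstituted alkenes or the hindered E-disubstituted alkene, while the aryl bromide is not expected to be hydrogenolysed under these acid-free conditions.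

Step 13
Reactants: 17 (Z)-styrenyl diol
Product: 18 triisopropyl{[(2S)-2-[(3E,6E,8S)-8-hydroxy-4,8,12-trimethyltrideca-3,6,11-trien-1-yl]-2,8-dimethyl-2H-chromen-6-yl]oxy}silane
Conditions: Pd(OAc)2 (5 mol %), rac-2-(di-tert-butylphosphino)-1,1'-binaphthyl (7 mol %), Cs2CO3 (1.5 equiv), toluene, 70 °C, argon, dark
Reagents that add atoms: none
Why: Intramolecular Buchwald–Hartwig-type C–O coupling, in which oxidative addition into the aryl C–Br bond, exchange of bromide for the tertiary alkoxide held close by the Z alkene and C–O reductive elimination (driven by the bulky di-tert-butylphosphine, with no β-hydrogen on the alkoxide to lose) close the pyran at O1–C8a, so the C2–O bond is not broken and C2 keeps its (S) configuration.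

Step 14
Reactants: 18 silyl-protected chromene
Product: 19 (2S)-2-[(3E,6E,8S)-8-hydroxy-4,8,12-trimethyltrideca-3,6,11-trien-1-yl]-2,8-dimethyl-2H-chromen-6-ol (CNP0155965.1)
Conditions: TBAF (1.1 equiv), AcOH (1.1 equiv), THF, 0 °C; neutral work-up, light excluded
Reagents that add atoms: none
Why: Fluoride-driven cleavage of the aryl silyl ether through Si–F bond formation, buffered with acetic acid so that neither phenoxide nor acid builds up and the tertiary allylic alcohol and the light-sensitive chromene should stay intact.

**Compound list**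
1 | geraniol | CC(C)=CCC/C(C)=C/CO | starting material
2 | [(2S,3S)-3-methyl-3-(4-methylpent-3-en-1-yl)oxiran-2-yl]methanol | CC(C)=CCC[C@]1(C)O[C@H]1CO | intermediate
3 | (2S,3R)-3-(chloromethyl)-2-methyl-2-(4-methylpent-3-en-1-yl)oxirane | CC(C)=CCC[C@]1(C)O[C@H]1CCl | intermediate
4 | lithium (3S)-1-chloro-3,7-dimethylocta-1,6-dien-3-olate (alkene geometry not defined and of no consequence) | [Li+].CC(C)=CCC[C@](C)([O-])C=CCl | intermediate
5 | (S)-3,7-dimethyloct-6-en-1-yn-3-ol | CC(C)=CCC[C@](C)(O)C#C | intermediate
6 | (3S,6E)-3,7-dimethyloct-6-en-1-yne-3,8-diol | OC/C(C)=C/CC[C@](C)(O)C#C | intermediate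
7 | (3S,6E)-8-chloro-3,7-dimethyloct-6-en-1-yn-3-ol | ClC/C(C)=C/CC[C@](C)(O)C#C | intermediate
8 | (1E,3S)-3,7-dimethyl-1-(tributylstannyl)octa-1,6-dien-3-ol | CC(C)=CCC[C@](C)(O)/C=C/[Sn](CCCC)(CCCC)CCCC | intermediate
9 | 4-methoxy-2-methylaniline | Cc1cc(OC)ccc1N | starting material
10 | 2-iodo-4-methoxy-6-methylaniline | Cc1cc(OC)cc(I)c1N | intermediate
11 | 2-iodo-4-methoxy-6-methylbenzenediazonium bromide | Cc1cc(OC)cc(I)c1[N+]#N.[Br-] | intermediate
12 | 2-bromo-1-iodo-5-methoxy-3-methylbenzene | Cc1cc(OC)cc(I)c1Br | intermediate
13 | 4-bromo-3-iodo-5-methylphenol | Cc1cc(O)cc(I)c1Br | intermediate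
14 | (4-bromo-3-iodo-5-methylphenoxy)triisopropylsilane | Cc1cc(O[Si](C(C)C)(C(C)C)C(C)C)cc(I)c1Br | intermediate
15 | (3S,6E,9E,11S)-3,7,11,15-tetramethylhexadeca-6,9,14-trien-1-yne-3,11-diol | CC(C)=CCC[C@](C)(O)/C=C/C/C(C)=C/CC[C@](C)(O)C#C | intermediate
16 | (3S,6E,9E,11S)-1-[2-bromo-3-methyl-5-(triisopropylsilyloxy)phenyl]-3,7,11,15-tetramethylhexadeca-6,9,14-trien-1-yne-3,11-diol | CC(C)=CCC[C@](C)(O)/C=C/C/C(C)=C/CC[C@](C)(O)C#Cc1cc(O[Si](C(C)C)(C(C)C)C(C)C)cc(C)c1Br | intermediate
17 | (1Z,3S,6E,9E,11S)-1-[2-bromo-3-methyl-5-(triisopropylsilyloxy)phenyl]-3,7,11,15-tetramethylhexadeca-1,6,9,14-tetraene-3,11-diol | CC(C)=CCC[C@](C)(O)/C=C/C/C(C)=C/CC[C@](C)(O)/C=C\c1cc(O[Si](C(C)C)(C(C)C)C(C)C)cc(C)c1Br | intermediate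
18 | triisopropyl{[(2S)-2-[(3E,6E,8S)-8-hydroxy-4,8,12-trimethyltrideca-3,6,11-trien-1-yl]-2,8-dimethyl-2H-chromen-6-yl]oxy}silane | CC(C)=CCC[C@](C)(O)/C=C/C/C(C)=C/CC[C@@]1(C)C=Cc2cc(O[Si](C(C)C)(C(C)C)C(C)C)cc(C)c2O1 | intermediate
19 | (2S)-2-[(3E,6E,8S)-8-hydroxy-4,8,12-trimethyltrideca-3,6,11-trien-1-yl]-2,8-dimethyl-2H-chromen-6-ol | CC(C)=CCC[C@](C)(O)/C=C/C/C(C)=C/CC[C@@]1(C)C=Cc2cc(O)cc(C)c2O1 | target

**Step count**
Total: 14 steps. Longest linear sequence: 9 steps (steps 1, 2, 3, 4, 5, 11, 12, 13, 14 from geraniol).

**Steps most likely to fail**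

1. Step 11. The π-allyl palladium intermediate may be intercepted before transmetalation, either by attack of the tertiary hydroxyl of 7 (tetrahydrofuran closure) or by allylpalladation of the tethered terminal alkyne, and the catalyst may lose activity between the two stages. The fallback sets out from 6 (with 14 and 8) and returns at 16; it caps the alkyne before any π-allyl is formed and gives up the one-flask linchpin. Sonogashira coupling of 6 with 14 (PdCl2(PPh3)2, CuI, i-Pr2NH, THF, rt) should give the aryl alkynediol (3S,6E)-1-[2-bromo-3-methyl-5-(triisopropylsilyloxy)phenyl]-3,7-dimethyloct-6-en-1-yne-3,8-diol F1. Corey–Kim chlorination of its primary allylic hydroxyl (NCS, Me2S, CH2Cl2, −40 to 0 °C) should give the allylic chloride (3S,6E)-1-[2-bromo-3-methyl-5-(triisopropylsilyloxy)phenyl]-8-chloro-3,7-dimethyloct-6-en-1-yn-3-ol F2. A separate Stille coupling of F2 with 8 (Pd2(dba)3, DMF, rt) then gives 16.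

2. Step 13. Oxidative addition and C–O reductive elimination at the doubly ortho-substituted aryl palladium centre may be slow, so that protodebromination, β-carbon elimination from the tertiary alkoxide or carbonate-induced loss of the silyl group overtakes ring closure. Any closure at O1–C2 would pass through an allylic cation or an ortho-quinone methide and lose C2, so the fallback keeps the O–aryl bond but changes metal, mechanism and halide. It sets out from 17 and returns at 18. A copper-catalysed aromatic Finkelstein reaction (CuI, NaI, trans-N,N'-dimethylcyclohexane-1,2-diamine, dioxane, 110 °C) should give the aryl iodide (1Z,3S,6E,9E,11S)-1-[2-iodo-3-methyl-5-(triisopropylsilyloxy)phenyl]-3,7,11,15-tetramethylhexadeca-1,6,9,14-tetraene-3,11-diol F3. An intramolecular Ullmann etherification through the copper alkoxide (CuI, 3,4,7,8-tetramethyl-1,10-phenanthroline, Cs2CO3, toluene, 110 °C) then closes the pyran to 18.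

3. Step 4. The allylic C–H oxidation may show poor site selectivity, stall at low conversion or over-oxidise to the enal, which would starve the longest branch of material. The fallback replaces C–H oxidation by cleavage and olefination; it sets out from 5 and returns at 6. Ozonolysis of the trisubstituted alkene, which reacts much faster than the alkyne (limiting O3 with a dye end-point indicator, CH2Cl2/MeOH, −78 °C; then Me2S), should give the hydroxy aldehyde (4S)-4-hydroxy-4-methylhex-5-ynal F4, which will sit largely as its lactol. An E-selective Wittig reaction with the stabilised ylide Ph3P=C(CH3)CO2Et (toluene, 60 °C) should give the enoate ethyl (2E,6S)-6-hydroxy-2,6-dimethyloct-2-en-7-ynoate F5. Reduction with i-Bu2AlH (CH2Cl2, −78 °C) then gives 6.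

**Further compounds**
F1 | step 11 | (3S,6E)-1-[2-bromo-3-methyl-5-(triisopropylsilyloxy)phenyl]-3,7-dimethyloct-6-en-1-yne-3,8-diol | OC/C(C)=C/CC[C@](C)(O)C#Cc1cc(O[Si](C(C)C)(C(C)C)C(C)C)cc(C)c1Br
F2 | step 11 | (3S,6E)-1-[2-bromo-3-methyl-5-(triisopropylsilyloxy)phenyl]-8-chloro-3,7-dimethyloct-6-en-1-yn-3-ol | ClC/C(C)=C/CC[C@](C)(O)C#Cc1cc(O[Si](C(C)C)(C(C)C)C(C)C)cc(C)c1Br
F3 | step 13 | (1Z,3S,6E,9E,11S)-1-[2-iodo-3-methyl-5-(triisopropylsilyloxy)phenyl]-3,7,11,15-tetramethylhexadeca-1,6,9,14-tetraene-3,11-diol | CC(C)=CCC[C@](C)(O)/C=C/C/C(C)=C/CC[C@](C)(O)/C=C\c1cc(O[Si](C(C)C)(C(C)C)C(C)C)cc(C)c1I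
F4 | step 4 | (4S)-4-hydroxy-4-methylhex-5-ynal | O=CCC[C@](C)(O)C#C
F5 | step 4 | ethyl (2E,6S)-6-hydroxy-2,6-dimethyloct-2-en-7-ynoate | CCOC(=O)/C(C)=C/CC[C@](C)(O)C#C
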